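L, X and J cannot be the whole content of Wednesday's closed flask: at 12.0 h they add up to 90.3% of the L charged. I call the missing part the gap, g.

| setting | Wednesday's | flask |
|---|---|---|
| L | 0.10 M | 0.10 M |
| E | 0.050 M | 0.100 M |
| remark | run made earlier |  |
| time |  | 5.0 d |

- Wednesday's (time / h: L / %, X / %, J / %): 1.50: 87.3, 6.1, 1.7; 3.00: 76.4, 11.3, 6.4; 5.00: 63.8, 16.2, 10.4; 6.00: 59.8, 18.3, 12.3; 8.00: 51.5, 21.8, 17.0; 10.0: 46.1, 22.8, 18.9; 12.0: 40.4, 26.1, 23.8

(standard deviation of a reading: 0.5 percentage points)

- the reaction counts as stopped when no species that holds the L changes by six tenths of a point or more over the second half of the time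

- which holds at 5.0 d: what has brought the reaction to rest, or that it has not come to rest (E has run out first / all of L has reacted / it is still moving / forward and back rates have come level)
- share of the L used up at 5.0 d
- X at 5.0 d, in percent of the L charged
- J at 5.0 d, in percent of the L charged

I read g in two ways. If g were a passing intermediate, it would follow the rate at which L is lost. In Wednesday's run that rate fell by a factor of 2.97 from the first interval to the last, so g should have shrunk, and it should vanish once L is gone. If g were a store held in balance with X, it would rise with X. The readings take g from 4.9 percentage points to 9.7 points, larger at the end, so the first of these two ways fails on Wednesday's readings. From 8.00 h on, the readings give 0.447 for the gap ratio ρ, the gap divided by X. My rule follows, for a flask in which the gap stands to X in this read ratio: X is what L and J leave of the charge, divided by one plus ρ.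

The forecast for the new flask was all of L has reacted, with 100% of L used, X 58% and J 42%. Those two add up to 100%, and of the intermediate it said “so it is gone by 120 h”. I agreed that L would be gone. But with the forecast's J, my rule gives X 40.1%, not 58%.

The flask gave all of L has reacted, with >99.9% of L used, X 46.7% and J 34.1%.

    L + E → Z + G (k = 1.80 L mol⁻¹ h⁻¹)
    Z ⇌ X (K = 10.0, k = 2.00 h⁻¹)
    Z ⇌ D (K = 3.10, k = 1.10 h⁻¹)
    L + G → J (k = 2.30 L mol⁻¹ h⁻¹)

With the flask's J, the rule gives X 45.5%; the gap there is D 14.5% and Z 4.67%. In the neighbour with 0.040 M of E, where L 20.3% remains, the rule gives X 27.6% against 28.3%. The flask itself had come to rest: L, the limiting reagent, stood at 0% with 34% of E left, and the largest move over the second half of the time was 0.02 points. In this flask, ten times the time leaves X at 46.7% and J at 34.1%, and the gap ratio at 0.411.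

The readings were computed on assumed constants; the scatter is artificial.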